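**Strategy.** Ring A is built, not substituted. It is a resorcinol diether (O1 on C7a, OMe on C6). Its carbon substituent at C5 sits para to O1, and its C3a–C7a edge is shared with the dihydrofuran ring. This is the pattern left when an O,O-ketene acetal adds across C6/C3 of a 4-methoxy-2-pyrone-5-carboxylate. The route therefore rests on cutting C3a–C4 and C7a–C7. One operation (cycloaddition, loss of CO2, loss of silanol) delivers the fully substituted benzene ring, while C2 and C3 pass through untouched. The precursor is the O-silyl ketene acetal of an enantiopure trans-4-methyl-5-aryl-γ-butyrolactone, made by anti-crotylboration.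

Key step: step 7

Remark on configuration: the target SMILES reads 2R,3R, with aryl and methyl trans. CIP priorities map one to one along the route. The descriptors 1R,2R (anti) in the homoallylic alcohol and diol, 4R,5R (trans) in the lactone and its ketene acetal, and 2R,3R in every dihydrobenzofuran all denote the same spatial arrangement.

Assumption: the (R)-configured phosphoric acid is taken to direct Re-face attack on the aldehyde, as it does with other aromatic aldehydes. If the sense proves opposite, the (S)-acid is used and nothing else changes.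

Step 1
Reactants: 1 3,4,5-trimethoxybenzaldehyde; 2 (E)-crotylboronic acid pinacol ester
Product: 4 (1R,2R)-2-methyl-1-(3,4,5-trimethoxyphenyl)but-3-en-1-ol, via pinacol borate ester 3 (not isolated)
Conditions: (R)-TRIP [(R)-3,3'-bis(2,4,6-triisopropylphenyl)-1,1'-binaphthalene-2,2'-diyl hydrogen phosphate, 5 mol %], 4 Å MS, PhMe, −30 °C; aq. NaHCO3 work-up
Reagents that add atoms: none
Why: Chiral-phosphoric-acid-catalysed crotylboration runs through a closed chair (Zimmerman–Traxler) transition state, so the E-geometry of 2 becomes the anti relationship, while the catalyst, bound to a boronate oxygen and the formyl hydrogen, exposes the Re face of 1 and sets 1R and 2R together.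

Step 2
Reactants: 4 (1R,2R)-2-methyl-1-(3,4,5-trimethoxyphenyl)but-3-en-1-ol
Product: 6 (1R,2R)-2-methyl-1-(3,4,5-trimethoxyphenyl)butane-1,4-diol, via bis-boron adduct 5 (not isolated)
Conditions: 9-BBN-H (2.5 equiv), THF, 0 °C → rt; then aq. NaOH, 30 % H2O2, 0 °C → rt
Reagents that add atoms: hydrogen peroxide, OO
Why: In this hydroboration–oxidation the bulky borane places boron on the terminal carbon of the monosubstituted alkene (one equivalent is consumed by the free OH), and C–B oxidation gives the primary alcohol without touching C1 or C2.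

Step 3
Reactants: 6 (1R,2R)-2-methyl-1-(3,4,5-trimethoxyphenyl)butane-1,4-diol
Product: 8 (4R,5R)-4-methyl-5-(3,4,5-trimethoxyphenyl)dihydrofuran-2(3H)-one, via lactol 7 (not isolated)
Conditions: TEMPO (15 mol %), PhI(OAc)2 (2.3 equiv), CH2Cl2, rt
Reagents that add atoms: none
Why: In this TEMPO/PhI(OAc)2 oxidative lactonisation the hindered oxoammonium ion oxidises the primary alcohol faster than the secondary benzylic one, the hydroxy aldehyde closes to lactol 7, and 7 is oxidised on to the lactone with both stereocentres untouched.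

Step 4
Reactants: 8 (4R,5R)-4-methyl-5-(3,4,5-trimethoxyphenyl)dihydrofuran-2(3H)-one
Product: 10 tert-butyl(dimethyl){[(4R,5R)-4-methyl-5-(3,4,5-trimethoxyphenyl)-4,5-dihydrofuran-2-yl]oxy}silane, via lithium enolate 9 (not isolated)
Conditions: LiN(i-Pr)2 (commercial solution, 1.1 equiv), THF, −78 °C; TBSCl (1.2 equiv), DMPU, −78 °C → rt; pentane, filtration, concentration, used at once
Reagents that add atoms: tert-butyldimethylsilyl chloride, CC(C)(C)[Si](C)(C)Cl
Why: Kinetic enolisation followed by O-silylation in THF/DMPU is the standard entry to tert-butyldimethylsilyl ketene acetals; only the C3 methylene is acidic and no leaving group lies β to the enolate, so C4 and C5 are preserved.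

Step 5
Reactants: 11 dimethyl 1,3-acetonedicarboxylate
Product: 13 methyl 4-hydroxy-2-oxo-2H-pyran-5-carboxylate, via methoxymethylene diester 12 (not isolated)
Conditions: HC(OMe)3 (1.05 equiv), Ac2O (2.2 equiv), 120 °C; evaporate; then 2 M aq. HCl, rt → 50 °C
Reagents that add atoms: trimethyl orthoformate, COC(OC)OC; water, O
Why: Alkoxymethylenation of one active methylene with orthoformate/Ac2O, then acid hydrolysis of the enol ether, frees a hydroxymethylene OH that lactonises onto the distal ester, a classical entry to 4-hydroxy-2-pyrone-5-carboxylates; limiting the orthoformate keeps it to monoformylation.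

Step 6
Reactants: 13 methyl 4-hydroxy-2-oxo-2H-pyran-5-carboxylate
Product: 15 methyl 4-methoxy-2-oxo-2H-pyran-5-carboxylate, via potassium pyronolate 14 (not isolated)
Conditions: Me2SO4 (1.1 equiv), K2CO3 (1.2 equiv), acetone, reflux
Reagents that add atoms: dimethyl sulfate, COS(=O)(=O)OC
Why: O-Alkylation of the ambident 4-hydroxy-2-pyrone anion with a hard methylating agent in acetone takes place at O4, as with other 4-hydroxy-2-pyrones, and the weak base leaves the pyrone ring closed.

Step 7
Reactants: 10 tert-butyl(dimethyl){[(4R,5R)-4-methyl-5-(3,4,5-trimethoxyphenyl)-4,5-dihydrofuran-2-yl]oxy}silane; 15 methyl 4-methoxy-2-oxo-2H-pyran-5-carboxylate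
Product: 18 methyl (2R,3R)-6-methoxy-3-methyl-2-(3,4,5-trimethoxyphenyl)-2,3-dihydrobenzofuran-5-carboxylate, via bridged lactone 16 (not isolated), via dihydroarene 17 (not isolated)
Conditions: 15 (2 equiv), PhMe (0.5 M), base-washed sealed tube, Ar, 110 °C; cool, DBU (0.3 equiv), 23 → 60 °C, same flask
Reagents that add atoms: none
Why: Proposed new method: the nucleophilic C3 of 10 bonds to pyrone C6 (β to the ester and vinylogously conjugated to the ring carbonyl) and pyrone C3 then closes onto the acetal carbon, in a strongly asynchronous or zwitterionic inverse-demand [4+2] addition that gives 16; cycloreversion expels CO2 to give 17, and DBU removes the C3a–H, which is γ to the ester, so that silanolate leaves C7a (E1cB) and the ring aromatises. The closest known reaction type is the Diels–Alder/decarboxylation/alcohol-loss cascade of methyl coumalate and of 3-carbomethoxy-2-pyrone with dialkyl ketene acetals and enol ethers, which gives para- or ortho-alkoxybenzoates; new here are the lactone-derived cyclic silyl ketene acetal, which turns the retained oxygen into a ring atom, and the 4-methoxy donor on the diene. Ring A is closed by an intermolecular [4+2] cycloaddition that joins the four pyrone carbons C3–C6 to the C3a–C7a edge of the existing five-membered ring, forming C3a–C4 and C7a–C7. No lasting stereocentre is made, since the four new sp3 centres of 16 are erased on aromatisation, so facial and endo/exo selectivity are irrelevant, and C2 and C3, which carry no acidic hydrogen, pass through unchanged. Two selectivities are needed: regiochemistry, secured by matching the largest donor coefficient (C3 of 10) with the most electrophilic pyrone carbon (C6), and expulsion of silanolate instead of O1, secured because silanolate is the better nucleofuge and because in the enolate of 17 both ring bonds at C7a lie near the nodal plane, leaving only the exocyclic C7a–OSi bond aligned with the π system; fluoride and protic acid are avoided because a free hemiketal would collapse with ring opening. The rate penalty of the 4-methoxy group is offset by the very high nucleophilicity of five-membered-ring silyl ketene acetals and by using the cheap pyrone in excess.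

Step 8
Reactants: 18 methyl (2R,3R)-6-methoxy-3-methyl-2-(3,4,5-trimethoxyphenyl)-2,3-dihydrobenzofuran-5-carboxylate
Product: 20 [(2R,3R)-6-methoxy-3-methyl-2-(3,4,5-trimethoxyphenyl)-2,3-dihydrobenzofuran-5-yl]methanol, via aluminium alkoxide 19 (not isolated)
Conditions: i-Bu2AlH (2.5 equiv), CH2Cl2, −78 → 0 °C; aq. potassium sodium tartrate
Reagents that add atoms: none
Why: Twofold hydride delivery from i-Bu2AlH reduces the aryl ester fully to the benzylic alcohol, while the aryl methyl ethers and the dihydrofuran ring are inert at these temperatures.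

Step 9
Reactants: 20 [(2R,3R)-6-methoxy-3-methyl-2-(3,4,5-trimethoxyphenyl)-2,3-dihydrobenzofuran-5-yl]methanol
Product: 21 (2R,3R)-6-methoxy-3-methyl-2-(3,4,5-trimethoxyphenyl)-2,3-dihydrobenzofuran-5-carbaldehyde
Conditions: activated MnO2 (15 equiv), CH2Cl2, rt
Reagents that add atoms: none
Why: MnO2 oxidation of a primary benzylic alcohol is neutral, selective and stops at the aldehyde, and C3–H stays unactivated because C3a is meta to the new carbonyl group.

Step 10
Reactants: 21 (2R,3R)-6-methoxy-3-methyl-2-(3,4,5-trimethoxyphenyl)-2,3-dihydrobenzofuran-5-carbaldehyde; 22 5-(ethylsulfonyl)-1-phenyl-1H-tetrazole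
Product: 25 (2R,3R)-6-methoxy-3-methyl-5-[(E)-prop-1-en-1-yl]-2-(3,4,5-trimethoxyphenyl)-2,3-dihydrobenzofuran, via potassium sulfonyl carbanion 23 (not isolated), via alkoxy sulfone adduct 24 (not isolated)
Conditions: 22 (1.3 equiv), KN(SiMe3)2 (1.25 equiv), DME, −60 °C; then 21, −60 °C → rt; sat. aq. NH4Cl
Reagents that add atoms: none
Why: In the Julia–Kocienski olefination a phenyltetrazolyl sulfone with a potassium counter-ion in DME adds through an open transition state to the anti adduct, and Smiles rearrangement with anti elimination of SO2 and tetrazololate gives the E-alkene, a preference that electron-rich aryl aldehydes reinforce.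

**Compound list**
1 | 3,4,5-trimethoxybenzaldehyde | COc1cc(C=O)cc(OC)c1OC | starting material
2 | (E)-crotylboronic acid pinacol ester | C/C=C/CB1OC(C)(C)C(C)(C)O1 | starting material
3 | pinacol borate ester of 4 (O–Bpin on the 1R carbinol) | C=C[C@@H](C)[C@@H](OB1OC(C)(C)C(C)(C)O1)c1cc(OC)c(OC)c(OC)c1 | intermediate
4 | (1R,2R)-2-methyl-1-(3,4,5-trimethoxyphenyl)but-3-en-1-ol (anti) | C=C[C@@H](C)[C@@H](O)c1cc(OC)c(OC)c(OC)c1 | intermediate
5 | bis-boron adduct: C4-(9-borabicyclo[3.3.1]nonan-9-yl) alkylborane and O-(9-borabicyclo[3.3.1]nonan-9-yl) borinate of 4 | C1CC2CCCC(C1)B2CC[C@@H](C)[C@@H](OB3C4CCCC3CCC4)c5cc(OC)c(OC)c(OC)c5 | intermediate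
6 | (1R,2R)-2-methyl-1-(3,4,5-trimethoxyphenyl)butane-1,4-diol | OCC[C@@H](C)[C@@H](O)c1cc(OC)c(OC)c(OC)c1 | intermediate
7 | (4R,5R)-4-methyl-5-(3,4,5-trimethoxyphenyl)tetrahydrofuran-2-ol (lactol, both anomers) | OC1C[C@@H](C)[C@H](c2cc(OC)c(OC)c(OC)c2)O1 | intermediate
8 | (4R,5R)-4-methyl-5-(3,4,5-trimethoxyphenyl)dihydrofuran-2(3H)-one (trans) | O=C1C[C@@H](C)[C@H](c2cc(OC)c(OC)c(OC)c2)O1 | intermediate
9 | lithium enolate of 8 | [Li]OC1=C[C@@H](C)[C@H](c2cc(OC)c(OC)c(OC)c2)O1 | intermediate
10 | tert-butyl(dimethyl){[(4R,5R)-4-methyl-5-(3,4,5-trimethoxyphenyl)-4,5-dihydrofuran-2-yl]oxy}silane | CC(C)(C)[Si](C)(C)OC1=C[C@@H](C)[C@H](c2cc(OC)c(OC)c(OC)c2)O1 | intermediate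
11 | dimethyl 1,3-acetonedicarboxylate | COC(=O)CC(=O)CC(=O)OC | starting material
12 | dimethyl 2-(methoxymethylene)-3-oxopentanedioate (alkene geometry open) | COC=C(C(=O)OC)C(=O)CC(=O)OC | intermediate
13 | methyl 4-hydroxy-2-oxo-2H-pyran-5-carboxylate | COC(=O)C1=COC(=O)C=C1O | intermediate
14 | potassium salt of 13 | [K+].COC(=O)C1=COC(=O)C=C1[O-] | intermediate
15 | methyl 4-methoxy-2-oxo-2H-pyran-5-carboxylate | COC(=O)C1=COC(=O)C=C1OC | intermediate
16 | bridged lactone: 2-oxabicyclo[2.2.2]oct-5-en-3-one fused to the tetrahydrofuran ring, OTBS on the acetal carbon; the two centres of 10 retained, the four new centres transient and left open | O=C1OC2C(C(=O)OC)=C(OC)C1C3(O[Si](C)(C)C(C)(C)C)O[C@@H](c4cc(OC)c(OC)c(OC)c4)[C@H](C)C23 | intermediate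
17 | methyl (2R,3R)-7a-(tert-butyldimethylsilyloxy)-6-methoxy-3-methyl-2-(3,4,5-trimethoxyphenyl)-2,3,3a,7a-tetrahydrobenzofuran-5-carboxylate (C3a/C7a cis-fused, transient) | COC(=O)C1=CC2[C@@H](C)[C@H](c3cc(OC)c(OC)c(OC)c3)OC2(O[Si](C)(C)C(C)(C)C)C=C1OC | intermediate
18 | methyl (2R,3R)-6-methoxy-3-methyl-2-(3,4,5-trimethoxyphenyl)-2,3-dihydrobenzofuran-5-carboxylate | COC(=O)c1cc2c(cc1OC)O[C@@H](c1cc(OC)c(OC)c(OC)c1)[C@@H]2C | intermediate
19 | diisobutylaluminium alkoxide of 20 | CC(C)C[Al](CC(C)C)OCc1cc2c(cc1OC)O[C@@H](c1cc(OC)c(OC)c(OC)c1)[C@@H]2C | intermediate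
20 | [(2R,3R)-6-methoxy-3-methyl-2-(3,4,5-trimethoxyphenyl)-2,3-dihydrobenzofuran-5-yl]methanol | OCc1cc2c(cc1OC)O[C@@H](c1cc(OC)c(OC)c(OC)c1)[C@@H]2C | intermediate
21 | (2R,3R)-6-methoxy-3-methyl-2-(3,4,5-trimethoxyphenyl)-2,3-dihydrobenzofuran-5-carbaldehyde | O=Cc1cc2c(cc1OC)O[C@@H](c1cc(OC)c(OC)c(OC)c1)[C@@H]2C | intermediate
22 | 5-(ethylsulfonyl)-1-phenyl-1H-tetrazole | CCS(=O)(=O)c1nnnn1-c1ccccc1 | starting material
23 | potassium α-sulfonyl carbanion of 22 | C[CH-]S(=O)(=O)c1nnnn1-c1ccccc1.[K+] | intermediate
24 | potassium β-alkoxy sulfone from 21 and 23 (two new centres transient) | CC(C([O-])c1cc2c(cc1OC)O[C@@H](c1cc(OC)c(OC)c(OC)c1)[C@@H]2C)S(=O)(=O)c1nnnn1-c1ccccc1.[K+] | intermediate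
25 | (2R,3R)-6-methoxy-3-methyl-5-[(E)-prop-1-en-1-yl]-2-(3,4,5-trimethoxyphenyl)-2,3-dihydrobenzofuran | C/C=C/c1cc2c(cc1OC)O[C@@H](c1cc(OC)c(OC)c(OC)c1)[C@@H]2C | target

**Total step count:** 10. **Longest linear sequence:** 8 (steps 1–4 and 7–10); steps 5–6 form the short convergent branch.

**Steps most likely to fail**

1. Step 7. Three things may go wrong.
- The cycloaddition may be too slow on a donor-substituted pyrone, so that hydrolysis or O-to-C silyl migration of the ketene acetal wins.
- The first bond may form without the second, through conjugate addition with silyl transfer or opening of the pyrone ring.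
- Aromatisation may take the concerted anti pathway across C3a–C7a, with cleavage of C7a–O1.

The fallback uses known chemistry. Ring A is taken from a quinone and the dihydrofuran ring is made instead. It sets out from 1 and 22 and comes back at 25. Carbanion 23 is added to 1 under the conditions of step 10, and the potassium alkoxide adduct F1 collapses to (E)-1,2,3-trimethoxy-5-(prop-1-en-1-yl)benzene F2. This alkene is combined with commercial 2-methoxy-1,4-benzoquinone and a stoichiometric chiral titanium TADDOLate in CH2Cl2 at −78 °C. The TADDOLate is made from TiCl4, Ti(Oi-Pr)4 and the TADDOL enantiomer that leads to the 2R,3R series. Chelation of the C1 carbonyl and the methoxy oxygen directs the alkene terminus to quinone C5. The benzylic cation is captured by the C4 carbonyl oxygen, and tautomerisation should give trans-(2R,3R)-6-methoxy-3-methyl-2-(3,4,5-trimethoxyphenyl)-2,3-dihydrobenzofuran-5-ol F3. Triflation (Tf2O, pyridine, CH2Cl2, 0 °C) gives the aryl triflate F4. Suzuki–Miyaura coupling with commercial (E)-prop-1-enylboronic acid pinacol ester (Pd(PPh3)4, K3PO4, dioxane/H2O, 80 °C) gives 25 with retention of alkene geometry.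

2. Step 4. Competing C-silylation, hydrolysis during isolation, or decay on storage before the cycloaddition may occur. The fallback replaces the silyl donor by a robust sulfur analogue. It sets out from 8 and comes back at 18. Lawesson's reagent (PhMe, 100 °C) converts 8 into (4R,5R)-4-methyl-5-(3,4,5-trimethoxyphenyl)dihydrofuran-2(3H)-thione F5. KN(SiMe3)2 (THF, −78 °C) gives the potassium enethiolate F6, which MeI alkylates on sulfur to the ketene O,S-acetal (2R,3R)-3-methyl-5-(methylsulfanyl)-2-(3,4,5-trimethoxyphenyl)-2,3-dihydrofuran F7. This compound tolerates water and chromatography. Heated with 15 as in step 7 (xylene, 140 °C if needed), it should pass through the methylsulfanyl bridged lactone F8 and the methylsulfanyl dihydroarene F9, and lose CO2 and methanethiol to give 18. Thiolate leaves far more readily than either oxygen, so retention of O1 is reinforced. The price is one more step and a weaker donor, and this variant still relies on the unproven cycloaddition of step 7.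

3. Step 10. The kinetic E-selectivity in the addition/elimination sequence may be insufficient. The fallback replaces kinetic by thermodynamic control. It sets out from 21 and comes back at 25. Wittig olefination (EtPPh3Br, KOt-Bu, THF, 0 °C) forms the alkene without regard to geometry, mainly the (Z)-propenyl isomer F10 beside 25. The mixture is then equilibrated with PdCl2(MeCN)2 (cat., CH2Cl2, rt), which drives conjugated propenylarenes to the more stable E-isomer 25 without affecting C2 or C3.

**Further compounds**
F1 | step 7 | potassium β-alkoxy sulfone from 1 and 23 | CC(C([O-])c1cc(OC)c(OC)c(OC)c1)S(=O)(=O)c1nnnn1-c1ccccc1.[K+]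
F2 | step 7 | (E)-1,2,3-trimethoxy-5-(prop-1-en-1-yl)benzene | C/C=C/c1cc(OC)c(OC)c(OC)c1
F3 | step 7 | (2R,3R)-6-methoxy-3-methyl-2-(3,4,5-trimethoxyphenyl)-2,3-dihydrobenzofuran-5-ol | Oc1cc2c(cc1OC)O[C@@H](c1cc(OC)c(OC)c(OC)c1)[C@@H]2C
F4 | step 7 | (2R,3R)-6-methoxy-3-methyl-2-(3,4,5-trimethoxyphenyl)-2,3-dihydrobenzofuran-5-yl trifluoromethanesulfonate | FC(F)(F)S(=O)(=O)Oc1cc2c(cc1OC)O[C@@H](c1cc(OC)c(OC)c(OC)c1)[C@@H]2C
F5 | step 4 | (4R,5R)-4-methyl-5-(3,4,5-trimethoxyphenyl)dihydrofuran-2(3H)-thione | S=C1C[C@@H](C)[C@H](c2cc(OC)c(OC)c(OC)c2)O1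
F6 | step 4 | potassium enethiolate of F5 | [K+].[S-]C1=C[C@@H](C)[C@H](c2cc(OC)c(OC)c(OC)c2)O1
F7 | step 4 | (2R,3R)-3-methyl-5-(methylsulfanyl)-2-(3,4,5-trimethoxyphenyl)-2,3-dihydrofuran | CSC1=C[C@@H](C)[C@H](c2cc(OC)c(OC)c(OC)c2)O1
F8 | step 4 | methylsulfanyl analogue of bridged lactone 16 (new centres transient) | O=C1OC2C(C(=O)OC)=C(OC)C1C3(SC)O[C@@H](c4cc(OC)c(OC)c(OC)c4)[C@H](C)C23
F9 | step 4 | methyl (2R,3R)-6-methoxy-3-methyl-7a-(methylsulfanyl)-2-(3,4,5-trimethoxyphenyl)-2,3,3a,7a-tetrahydrobenzofuran-5-carboxylate | COC(=O)C1=CC2[C@@H](C)[C@H](c3cc(OC)c(OC)c(OC)c3)OC2(SC)C=C1OC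
F10 | step 10 | (2R,3R)-6-methoxy-3-methyl-5-[(Z)-prop-1-en-1-yl]-2-(3,4,5-trimethoxyphenyl)-2,3-dihydrobenzofuran | C/C=C\c1cc2c(cc1OC)O[C@@H](c1cc(OC)c(OC)c(OC)c1)[C@@H]2C
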